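I counted the target of this flask as a molar concentration, c(target), because the percent asked for is simply c(target) divided by the solid charged.

| flask | solid substrate | partner | remark | time |
|---|---|---|---|---|
| ochre | 0.12 M | 0.20 M | run made earlier |  |
| teal | 0.19 M | 0.20 M | run made earlier |  |
| red | 0.25 M | 0.40 M | run made earlier |  |
| flask | 0.25 M | 0.200 M |  | 8.0 min |
- ochre (time / min: target / %, dissolved substrate / %): 2.50: 17.7, 0.2; 5.00: 25.6, 0.1; 8.00: 30.3, 0.6; 10.0: 27.9, 0
- teal (time / min: target / %, dissolved substrate / %): 1.33: 6.8, 0; 3.00: 12.4, 0; 6.00: 17.3, 0; 10.0: 19.7, 0.3
- red (time / min: target / %, dissolved substrate / %): 0.833: 4.1, 0; 2.00: 8.0, 0.4; 4.00: 10.9, 0.1; 10.0: 16.6, 0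

(each reading ± 0.3 percentage points)
1. how much target there is at 8.0 min, in percent of the solid substrate charged
2. concentration of dissolved substrate in solution at 8.0 min, in percent of saturation
- solid substrate is a solid; its amount is given per volume of the solution
- what was read earlier has a scatter of 0.3 percentage points, one standard deviation
- at the start none of the solid substrate is in solution
- dissolved substrate means what is dissolved; the solid is not counted in it

I began with the main step alone, a steady feed of target. The earliest red reading gives 0.0123 M min⁻¹, and over 8.0 min that makes 0.0984 M. This is more than the 0.0374 M of the last teal reading.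

So I added a first-order loss of target, which bends c(target) towards a ceiling. Taking that teal reading as the ceiling, feed over ceiling gave a loss constant of 0.329 min⁻¹, and c(target) at 8.0 min came to 0.0347 M. But at 10.0 min the curve was still short of its ceiling, so I put this constant back in and went round once more. The ceiling became 0.0389 M, the constant 0.316 min⁻¹, and I had 0.0358 M, the molar target at the asked time.

Last came the solid charge, which in this reckoning enters as the divisor. Ochre, with 0.12 M of solid, read 0.0364 M at 8.00 min. For the flask with 0.25 M I committed to 14.3%. Dissolved substrate read 0.6% at most, in ochre; these readings are percentages of the solid charged and give no solubility to hold them against, so I gave no number for sat.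

The forecast gave 14.5% of target, slightly above my figure, and 90% of saturation, on the ground that “dissolution appears to limit the rate”.

The flask gave 14.5% of target, which is 0.0362 M against my 0.0358 M, and 0.668% of saturation.

    dissolved substrate + target → side product (k = 1.00 M⁻¹ s⁻¹)
    solid substrate ⇌ dissolved substrate, rate k2*(cs2 - [dissolved substrate]) while solid is left; crystals form when [dissolved substrate] > cs2 (solubility = 0.0830 M, k = 0.00260 s⁻¹)
    target ⇌ isomer of the product (K = 5.10, k = 0.00590 s⁻¹)
    dissolved substrate + partner → target (k = 3.40 M⁻¹ s⁻¹)

In the flask, the half-life of dissolved substrate by the making of target alone, at the charged concentrations, was 1.0 s, much shorter than the 8.0 min of the run. At 8.00 min it was made 1.00 times as fast as it was used up, a steady state. Divided by the 0.15 M of solid substrate in a neighbour flask, 0.0358 M gives 23.9%, and that flask holds 24.1% of target at 8.00 min.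

The runs come from a simulation from invented constants, noise included.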